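The readings are calculated for an exercise; noise was put on by code.

A slow flask invites the thought that time is what it lacks, and on that two chemists part over the flask below, a racemate offered to a single-handed catalyst.

| setting | ash | elm | flask |
|---|---|---|---|
| left-handed substrate | 0.070 M | 0.11 M | 0.050 M |
| right-handed substrate | 0.070 M | 0.11 M | 0.050 M |
| protic impurity | 0.050 M | 0.050 M | 0.0500 M |
| solid reagent | 0.060 M | 0.060 M | 0.0600 M |
| free catalyst | 0.50 mM | 0.50 mM | 0.50 mM |
| stray impurity | 0.72 mM | 0.72 mM | 0.72 mM |
| remark | run made earlier | run made earlier |  |
| time |  |  | 6.0 h |

| run | time / h | right-handed substrate / % | left-handed substrate / % | left-handed product / % |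
|---|---|---|---|---|
| ash | 1.00 | 47.7 | 45.5 | 4.2 |
| ash | 2.00 | 48.1 | 43.6 | 6.3 |
| ash | 3.00 | 47.1 | 43.5 | 8.1 |
| ash | 4.00 | 46.4 | 41.5 | 7.7 |
| ash | 5.00 | 46.5 | 41.6 | 8.3 |
| ash | 6.00 | 47.4 | 42.3 | 7.5 |
| elm | 0.417 | 49.0 | 48.2 | 1.0 |
| elm | 1.33 | 49.1 | 46.0 | 4.5 |
| elm | 2.00 | 48.1 | 44.3 | 4.7 |
| elm | 3.00 | 47.9 | 44.5 | 6.5 |
| elm | 5.00 | 48.1 | 43.8 | 6.5 |
| elm | 6.00 | 48.1 | 43.6 | 6.8 |

(standard deviation of a reading: 0.5 percentage points)

- free catalyst is single-handed; left-handed substrate and right-handed substrate are mirror images of each other, charged as a racemate, each of them at the stated concentration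
- solid, in amounts per volume of the solution: solid reagent
- on the list of suspects stand: coupling partner + free catalyst + left-handed substrate -> free catalyst + left-handed product; coupling partner + free catalyst + right-handed substrate -> free catalyst + right-handed product; coupling partner + protic impurity -> quenched reagent; free catalyst + stray impurity -> spent catalyst; solid reagent <-> coupling partner
- at the start none of the solid reagent is in solution

1. whether the excess of right-handed substrate over left-handed substrate among what is left of the two reaches 90% by 6.0 h (no / yes)
2. the highest excess of right-handed substrate over left-handed substrate among what is left of the two up to 6.0 h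

Call the reach of a substrate the natural logarithm of its charged c over its c left. On the list of suspects both coupling steps use the same coupling partner and free catalyst, so in any run following those steps the ratio of the two reaches stays constant. Pooled over the plateau readings of ash, from 4.00 h, and elm, from 3.00 h, that ratio reads 2.88, and this selectivity factor s turns a left-handed reach x into a right-handed reach x/s, and so into an excess. An excess of 90% then asks for a reach of 4.51, which leaves 1.10% of the left-handed charge, so neither chemist expects it in this flask.

They part on the height. The patient one extends the pace of ash up to 1.00 h, 0.0943 h⁻¹, over 6.0 h, which gives a reach of 0.566 and, through s, an excess of 18.3%. The other holds “Both runs level off by about 3 h, so something runs out.” and forecasts no and 7%. My own reckoning on that side, carrying over the plateau reach of ash, 0.179, gives 5.84%, a little lower than the forecast.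

The flask gives no and 6.14%, so the plateau view stands. At 3.00 h the flask holds 0.265% of its free catalyst, while c(coupling partner) is 0.0161 M. The flask ends with 82% of its left-handed substrate left, a reach of 0.194, for which s gives an excess of 6.32%.

    coupling partner + free catalyst + left-handed substrate → free catalyst + left-handed product (k = 7100 L² mol⁻² min⁻¹)
    coupling partner + free catalyst + right-handed substrate → free catalyst + right-handed product (k = 2600 L² mol⁻² min⁻¹)
    coupling partner + protic impurity → quenched reagent (k = 0.130 L mol⁻¹ min⁻¹)
    free catalyst + stray impurity → spent catalyst (k = 120 L mol⁻¹ min⁻¹)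
    solid reagent ⇌ coupling partner, rate k5*(cs5 - [coupling partner]) while solid is left; crystals form when [coupling partner] > cs5 (solubility = 47.0 mM, k = 0.00530 min⁻¹)

The patient view comes nearer in the neighbour with 2.9 × 10⁻⁴ M of stray impurity, where 42.0% of the free catalyst stands at 6.00 h, with c(coupling partner) down to 4.41 × 10⁻⁵ M, and 28% of the left-handed substrate is left, a reach of 1.29, further than the patient 0.566. There s gives 39.6%, and the computed top is 38.6%.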